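What share of its charge does the alder run turn into product by 12 min, when its charge of starting material lies below that of every run so far?

| setting | ash | oak | birch | larch | alder |
|---|---|---|---|---|---|
| starting material | 0.150 M | 0.0600 M | 0.150 M | 0.0750 M | 0.0330 M |
| reagent | 0.375 M | 0.285 M | 0.375 M | 0.375 M | 0.375 M |
| catalyst | 0.00150 M | 0.00150 M | 0.00150 M | 0.00150 M | 0.00150 M |
| product |  |  | 0.0450 M |  |  |
| time |  |  |  |  | 12 min |

| run | time / min | [product] / M |
|---|---|---|
| ash run | 0.43 | 0.0033 |
| ash run | 1.3 | 0.0075 |
| ash run | 2.5 | 0.0132 |
| ash run | 4.0 | 0.0209 |
| ash run | 5.7 | 0.0299 |
| ash run | 7.6 | 0.0409 |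
| ash run | 9.7 | 0.0508 |
| ash run | 12 | 0.0605 |
| oak run | 0.43 | 9 × 10⁻⁴ |
| oak run | 1.3 | 0.0045 |
| oak run | 2.5 | 0.0077 |
| oak run | 4.0 | 0.0142 |
| oak run | 5.7 | 0.0172 |
| oak run | 7.6 | 0.0218 |
| oak run | 9.7 | 0.0283 |
| oak run | 12 | 0.0302 |
| birch run | 0.43 | 0.0457 |
| birch run | 1.3 | 0.0538 |
| birch run | 2.5 | 0.0589 |
| birch run | 4.0 | 0.0688 |
| birch run | 5.7 | 0.0757 |
| birch run | 7.6 | 0.0854 |
| birch run | 9.7 | 0.0963 |
| birch run | 12 | 0.1078 |
| larch run | 0.43 | 0.0030 |
| larch run | 1.3 | 0.0051 |
| larch run | 2.5 | 0.0087 |
| larch run | 4.0 | 0.0162 |
| larch run | 5.7 | 0.0231 |
| larch run | 7.6 | 0.0265 |
| larch run | 9.7 | 0.0351 |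
| larch run | 12 | 0.0401 |

(standard deviation of a reading: 0.001 M)

- Overall: starting material + reagent -> product, with catalyst as catalyst.
- Constant volume, constant temperature.
- A reading of a species includes what of it is bound.
- An order is taken over about fifteen percent of the charge, up and down.

* how the opening rate goes with [starting material] round the charge of the ash run: the exponent of the rate at two percent of starting material gone to product (one fixed amount of product, the same in the runs compared)
* how the opening rate goes with [reagent] round the charge of the ash run: the exponent of the rate at two percent of starting material gone to product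
* the oak run starts with 0.0900 M less of starting material and of reagent than the ash run, and with no product. Compared where both hold the same amount of starting material, once fifteen percent of what the oak run was charged with has turned into product, is the oak run faster, slower or alike (within a tenth)?
* product in the alder run at 12 min, as a share of the starting material charged

A share can be carried from one flask to another as a clock, the apparent first-order constant of a run, defined as the natural logarithm of charge over what remains, divided by the time: the larch run, with 53.5% of its charge turned by 12 min, reads 0.0638 min⁻¹. The ash run, at the same reagent charge and with twice the starting material, has turned 40.3% and reads 0.0430 min⁻¹, so the clock runs faster at the lower charge.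

My own bracket for the alder run starts from below. Between 7.6 min and 12 min the larch run reads a clock of 0.0748 min⁻¹, with a scatter near 0.00802 min⁻¹, while it still holds more starting material than the alder run is charged with. Held for 12 min, that clock turns 59.2% of the alder charge, and this is my floor, an estimate that carries the scatter of that reading. From above, the climb from the ash run to the larch run, continued as a power of the charge down to the alder charge, gives a clock of 0.102 min⁻¹ and a share of 70.4%. That ceiling rests on an assumption of mine, not on a reading: that the climb flattens as the charge falls.

The forecast, on the view “This looks like saturation”, gives orders of 0.35 in starting material and 0.1 in reagent, calls the oak and ash runs alike, and puts the alder run at 63%, inside the bracket.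

The alder run gives 61.4%, also inside the bracket; the order in starting material comes to 0.32 against the forecast's 0.35, the oak run against the ash run comes out alike, with a rate ratio of 1.0, and the forecast parts from the flask on the order in reagent, 0.63 against 0.1.

    catalyst + starting material ⇌ catalyst-substrate complex (229.2 M⁻¹ min⁻¹, 6.240 min⁻¹)
    catalyst-substrate complex + reagent → product + catalyst (22.74 M⁻¹ min⁻¹)
    starting material + reagent ⇌ idle substrate-reagent adduct, settled at all times (3.040 M⁻¹)

As a clock the alder share reads 0.0794 min⁻¹, above the 0.0638 min⁻¹ of the larch run. The oak run, charged with less starting material and less reagent than the larch run, comes to half its charge at 11.1 min, a clock of 0.0624 min⁻¹, slower than the 0.0640 min⁻¹ of the larch run at its own half.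

The runs were computed for substances that don't exist, and the scatter is random.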